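- Two questions stood before me, and one decision hung on the late one: keep the stop and the charge of the flask, or change them.

| flask | starting material | remark | time |
|---|---|---|---|
| larch | 0.034 M | run made earlier |  |
| cedar | 0.075 M | run made earlier |  |
| flask | 0.050 M |  | 4.0 min |

- larch (time / min: isomer of the product A / %, target / %): 1.33: 21.6, 75.0; 2.50: 8.7, 89.7; 4.00: 4.7, 94.8; 5.00: 4.6, 95.0
- cedar (time / min: isomer of the product A / %, target / %): 0.417: 54.8, 37.8; 0.833: 34.3, 61.2; 2.00: 10.2, 88.3; 5.00: 1.6, 97.8

(readings scatter by 0.5 percentage points)

- percent here means starting material units held: one idle adduct counts as two
- what is said of target includes idle adduct and crystals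
- crystals is a solid; its amount is given per volume of the solution
- the numbers in the tables scatter with a standard deviation of 0.5 percentage points
- steps thought possible: target <-> isomer of the product B; isomer of the product A <-> starting material; starting material <-> target; target <-> isomer of the product A; crystals <-> target; starting material + target <-> idle adduct
- in an amount of target, one idle adduct counts as one target

- ratio of isomer of the product A to target at 0.10 s
- ratio of isomer of the product A to target at 4.0 min

- I left the early ratio out of my reckoning because the first reading, at 0.417 min, comes later than 0.10 s.
- In the cedar run I subtracted the last reading, 1.6%, from the isomer of the product A as a level. The excess above it fell at 1.14 min⁻¹, a pseudo-first-order decay with a half-life of 0.606 min.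
- I counted turnovers, the stop time divided by that half-life: 6.60.
- Back-extrapolated, the excess started near 85.7%, so 0.881% remained at the stop.
- After removing the excess left at 5.00 min, 0.281%, from both last readings, I took the mean level of c(isomer of the product A): 0.00123 M.
- In the flask that level is 2.46%, more than the excess. A longer wait could therefore take off no more than the excess of 0.881%, so I kept the stop. Taken as one concentration, the level counts for less in percent at a larger charge, so the charge was the setting to weigh. I held it at 0.050 M as a choice, since that is the flask asked about, and my ratio was 0.0346.
- The forecast, a little higher, gave 0.035 late and 40 early, reading the level as “crystals pin dissolved target at saturation”.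
- The flask gave 0.0353 at 4.0 min and 91.2 at 0.10 s, and its isomer of the product A peaked at 85.3% after 0.00962 min.

    target ⇌ isomer of the product B (K = 0.210, k = 0.0140 s⁻¹)
    isomer of the product A ⇌ starting material (k = 1.40 s⁻¹)
    starting material ⇌ target (K = 2.70, k = 0.0910 s⁻¹)
    target ⇌ isomer of the product A (K = 2.50, k = 0.0240 s⁻¹)
    crystals ⇌ target, rate k5*(cs5 - [target]) while solid is left; crystals form when [target] > cs5 (solubility = 0.520 mM, k = 2.20 s⁻¹)
    starting material + target ⇌ idle adduct, settled at all times (K = 23.0 M⁻¹)

- From 3.38% at 4.00 min, the flask fell to 2.60% at 40.0 min, a drop of 0.78 percentage points against the 0.881% that 6.60 turnovers had left. The neighbouring flask, charged with 0.030 M, had the same count at 4.00 min, so level plus excess gave 4.98%, and it held 5.10%.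

(The numbers in the tables stem from a simulated flask from invented constants; scatter was added.)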